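**Target as read from the SMILES:** methyl 2-[(3S,6R)-6-methoxy-6-[(6E)-hexadec-6-ene-4,15-diyn-1-yl]-1,2-dioxan-3-yl]acetate. The ring CH carbon is S and the peroxyketal carbon is R, so OMe and CH2CO2Me are cis (OMe axial, both carbon substituents equatorial).

## Retrosynthetic overview

1. Target 26 ⇐ C‑desilylation ⇐ Sonogashira C(sp)–C(sp2) union of dioxane alkyne 16 with (E)‑vinyl iodide 24.
2. The only ring (1,2‑dioxane) is closed by 6‑exo SN2 of a hydroperoxy ketal on a secondary mesylate (inversion sets the ring CH). Acid/MeOH then equilibrates the peroxyketal carbon to the anomerically favoured cis isomer, and CH2OTBS is taken to CO2Me.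
3. The hydroperoxy‑ketal mesylate ⇐ ozonolysis in MeOH of a 1,1‑disubstituted alkene ⇐ Wittig on a γ‑hydroxy ketone ⇐ hept‑6‑yn‑2‑one hydrazone anion + (S)‑epoxide 7 (from but‑3‑en‑1‑ol by hydrolytic kinetic resolution).
4. 24 ⇐ Takai olefination ⇐ oxidation ⇐ C‑silylation ⇐ alkyne zipper ⇐ propargyl alcohol + 1‑bromoheptane.

## Route

Step 1
Reactants: 1 hex-5-ynoic acid
Product: 2 hept-6-yn-2-one
Conditions: MeLi (3.3 equiv), THF, 0 °C → rt; inverse quench into cold 1 M HCl
Reagents that add atoms: methyllithium, [Li]C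
Why: Organolithium addition to a lithium carboxylate gives a stable gem‑dialkoxide that collapses to the methyl ketone only on quench, the extra equivalents being consumed by CO2H and C≡C–H.

Step 2
Reactants: 2 hept-6-yn-2-one
Product: 3 2-(hept-6-yn-2-ylidene)-1,1-dimethylhydrazine (E/Z mixture)
Conditions: Me2NNH2 (3 equiv), AcOH (cat.), EtOH, reflux
Reagents that add atoms: N,N-dimethylhydrazine, CN(C)N
Why: Hydrazone condensation converts the ketone into an aza‑enolate precursor that can be metalated regioselectively at the methyl group.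

Step 3
Reactants: 4 but-3-en-1-ol
Product: 5 (but-3-en-1-yloxy)(tert-butyl)dimethylsilane
Conditions: TBSCl, imidazole, CH2Cl2, 0 °C → rt
Reagents that add atoms: tert-butyldimethylsilyl chloride, CC(C)(C)[Si](C)(C)Cl
Why: Silyl ether formation masks the future carboxyl carbon as a robust, non‑acidifying CH2OTBS group.

Step 4
Reactants: 5 (but-3-en-1-yloxy)(tert-butyl)dimethylsilane
Product: 6 rac-tert-butyldimethyl[2-(oxiran-2-yl)ethoxy]silane
Conditions: mCPBA, CH2Cl2, 0 °C → rt
Reagents that add atoms: mCPBA, OOC(=O)c1cccc(Cl)c1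
Why: Prilezhaev epoxidation of the terminal alkene gives the racemic terminal epoxide.

Step 5
Reactants: 6 rac-tert-butyldimethyl[2-(oxiran-2-yl)ethoxy]silane
Product: 7 (S)-tert-butyldimethyl[2-(oxiran-2-yl)ethoxy]silane
Conditions: (S,S)-(salen)Co(III)OAc (0.5 mol %), H2O (0.55 equiv), THF, 0 °C → rt; distil epoxide from diol
Reagents that add atoms: none
Why: Jacobsen hydrolytic kinetic resolution, in which the (S,S) catalyst hydrolyses the (R)‑oxirane and leaves the (S)‑epoxide in >99% ee; this is the source of the ring CH stereocentre.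

Step 6
Reactants: 3 2-(hept-6-yn-2-ylidene)-1,1-dimethylhydrazine; 7 (S)-tert-butyldimethyl[2-(oxiran-2-yl)ethoxy]silane
Product: 9 (9R)-11-[(tert-butyldimethylsilyl)oxy]-9-hydroxyundec-1-yn-6-one, via hydroxy hydrazone 8 (not isolated)
Conditions: n-BuLi (2.1 equiv), THF, −78 → 0 °C; 7, −78 °C → rt; then AcOH/NaOAc/THF/H2O (pH 5), rt
Reagents that add atoms: water, O
Why: Corey–Enders hydrazone alkylation, in which the aza‑enolate formed at the methyl carbon (the acetylide is a bystander) opens the epoxide at CH2 by SN2 so the stereocentre is untouched, and buffered hydrolysis frees the ketone.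

Step 7
Reactants: 9 (9R)-11-[(tert-butyldimethylsilyl)oxy]-9-hydroxyundec-1-yn-6-one
Product: 10 (3R)-1-[(tert-butyldimethylsilyl)oxy]-6-methylideneundec-10-yn-3-ol
Conditions: Ph3PCH3Br (3.5 equiv), KOtBu (3.3 equiv), THF, 0 °C → rt
Reagents that add atoms: methyltriphenylphosphonium bromide, C[P+](c1ccccc1)(c1ccccc1)c1ccccc1.[Br-]
Why: Wittig methylenation with excess ylide (which tolerates the alkoxide and acetylide) turns the ketone into the 1,1‑disubstituted alkene needed for ozonolytic hydroperoxy‑ketal formation.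

Step 8
Reactants: 10 (3R)-1-[(tert-butyldimethylsilyl)oxy]-6-methylideneundec-10-yn-3-ol
Product: 11 (3R)-1-[(tert-butyldimethylsilyl)oxy]-6-methylideneundec-10-yn-3-yl methanesulfonate
Conditions: MsCl, Et3N, CH2Cl2, 0 °C
Reagents that add atoms: methanesulfonyl chloride, CS(=O)(=O)Cl
Why: Sulfonylation activates the carbinol with retention, and because the carboxyl carbon is still CH2OTBS there is no acidic α‑CH2 to trigger E1cB elimination.

Step 9
Reactants: 11 (3R)-1-[(tert-butyldimethylsilyl)oxy]-6-methylideneundec-10-yn-3-yl methanesulfonate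
Product: 12 (3R)-1-[(tert-butyldimethylsilyl)oxy]-6-hydroperoxy-6-methoxyundec-10-yn-3-yl methanesulfonate (1:1 epimers at C6)
Conditions: O3, CH2Cl2/MeOH (4:1), −78 °C, Sudan Red end point; N2 purge, no reductant
Reagents that add atoms: ozone, [O-][O+]=O; methanol, CO
Why: Criegee ozonolysis in methanol puts the carbonyl oxide on the substituted carbon, where MeOH traps it as the α‑methoxy hydroperoxide, and the alkene reacts far faster than the terminal alkyne.

Step 10
Reactants: 12 (3R)-1-[(tert-butyldimethylsilyl)oxy]-6-hydroperoxy-6-methoxyundec-10-yn-3-yl methanesulfonate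
Product: 13 tert-butyl{2-[(3S)-6-methoxy-6-(pent-4-yn-1-yl)-1,2-dioxan-3-yl]ethoxy}dimethylsilane (both C6 epimers)
Conditions: KOtBu (1.05 equiv), 18-crown-6, THF, 0 °C
Reagents that add atoms: none
Why: Intramolecular Williamson‑type 6‑exo‑tet SN2 of the peroxy anion on the secondary mesylate closes the 1,2‑dioxane with clean inversion, setting the ring CH as S.

Step 11
Reactants: 13 tert-butyl{2-[(3S)-6-methoxy-6-(pent-4-yn-1-yl)-1,2-dioxan-3-yl]ethoxy}dimethylsilane
Product: 14 2-[(3S,6R)-6-methoxy-6-(pent-4-yn-1-yl)-1,2-dioxan-3-yl]ethan-1-ol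
Conditions: TsOH·H2O (10 mol %), MeOH, rt; chromatography, minor trans epimer resubmitted
Reagents that add atoms: methanol, CO
Why: Acid‑catalysed peroxyketal exchange through the peroxycarbenium ion equilibrates the ketal carbon to the thermodynamic isomer (anomeric axial OMe, both carbon substituents equatorial, i.e. 6R cis), while the same acid methanolysis removes the TBS ether.

Step 12
Reactants: 14 2-[(3S,6R)-6-methoxy-6-(pent-4-yn-1-yl)-1,2-dioxan-3-yl]ethan-1-ol
Product: 15 2-[(3S,6R)-6-methoxy-6-(pent-4-yn-1-yl)-1,2-dioxan-3-yl]acetic acid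
Conditions: TEMPO (20 mol %), PhI(OAc)2 (2.2 equiv), MeCN/H2O (1:1), rt
Reagents that add atoms: water, O
Why: Oxoammonium (TEMPO/BAIB) oxidation takes the primary alcohol through the aldehyde hydrate to the acid without touching the O–O bond, the peroxyketal or the alkyne.

Step 13
Reactants: 15 2-[(3S,6R)-6-methoxy-6-(pent-4-yn-1-yl)-1,2-dioxan-3-yl]acetic acid
Product: 16 methyl 2-[(3S,6R)-6-methoxy-6-(pent-4-yn-1-yl)-1,2-dioxan-3-yl]acetate
Conditions: TMSCHN2, toluene/MeOH (4:1), 0 °C
Reagents that add atoms: (trimethylsilyl)diazomethane, C[Si](C)(C)C=[N+]=[N-]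
Why: Diazoalkane esterification methylates the carboxylic acid under neutral conditions that cannot open the β‑peroxy ester by retro‑oxa‑Michael reaction.

Step 14
Reactants: 17 prop-2-yn-1-ol; 18 1-bromoheptane
Product: 19 dec-2-yn-1-ol
Conditions: LiNH2 (2.2 equiv), liq. NH3/THF, −33 °C
Reagents that add atoms: none
Why: Alkylation of the propargyl alcohol dianion occurs at the more nucleophilic acetylide carbon in an SN2 reaction with the primary bromide.

Step 15
Reactants: 19 dec-2-yn-1-ol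
Product: 20 dec-9-yn-1-ol
Conditions: KH (4 equiv), H2N(CH2)3NH2, 0 °C → rt; then H2O
Reagents that add atoms: none
Why: The acetylene zipper (KAPA) walks the triple bond along the chain by propargyl–allenyl isomerisations and is driven to the terminus by irreversible formation of the terminal acetylide.

Step 16
Reactants: 20 dec-9-yn-1-ol
Product: 22 10-(trimethylsilyl)dec-9-yn-1-ol, via O-silyl ether 21 (not isolated)
Conditions: n-BuLi (2.2 equiv), THF, −78 °C; TMSCl (2.5 equiv), → rt; then 1 M HCl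
Reagents that add atoms: chlorotrimethylsilane, C[Si](C)(C)Cl
Why: Silylation of the alkoxide/acetylide dianion followed by selective acid hydrolysis of the labile O–Si bond leaves the C‑silyl alkyne, which blocks this terminus in the later Sonogashira coupling.

Step 17
Reactants: 22 10-(trimethylsilyl)dec-9-yn-1-ol
Product: 23 10-(trimethylsilyl)dec-9-ynal
Conditions: TEMPO (10 mol %), PhI(OAc)2 (1.1 equiv), CH2Cl2, rt
Reagents that add atoms: none
Why: Anhydrous TEMPO/BAIB oxidation stops cleanly at the aldehyde.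

Step 18
Reactants: 23 10-(trimethylsilyl)dec-9-ynal
Product: 24 [(10E)-11-iodoundec-10-en-1-yn-1-yl]trimethylsilane
Conditions: CrCl2 (6 equiv), CHI3 (2 equiv), dioxane/THF (6:1), 0 °C → rt
Reagents that add atoms: iodoform, IC(I)I
Why: Takai olefination through a gem‑dichromium carbenoid gives the one‑carbon‑homologated vinyl iodide with high E selectivity (best in dioxane/THF).

Step 19
Reactants: 16 methyl 2-[(3S,6R)-6-methoxy-6-(pent-4-yn-1-yl)-1,2-dioxan-3-yl]acetate; 24 [(10E)-11-iodoundec-10-en-1-yn-1-yl]trimethylsilane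
Product: 25 methyl 2-[(3S,6R)-6-methoxy-6-[(6E)-16-(trimethylsilyl)hexadec-6-ene-4,15-diyn-1-yl]-1,2-dioxan-3-yl]acetate
Conditions: Pd(PPh3)4 (5 mol %), CuI (10 mol %), Et3N, THF (degassed), rt
Reagents that add atoms: none
Why: Sonogashira coupling joins the only free terminal alkyne to the vinyl iodide with retention of E geometry, and dialkyl peroxides and peroxyketals are not reduced by Pd(0)/Cu(I)/amine at room temperature.

Step 20
Reactants: 25 methyl 2-[(3S,6R)-6-methoxy-6-[(6E)-16-(trimethylsilyl)hexadec-6-ene-4,15-diyn-1-yl]-1,2-dioxan-3-yl]acetate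
Product: 26 methyl 2-[(3S,6R)-6-methoxy-6-[(6E)-hexadec-6-ene-4,15-diyn-1-yl]-1,2-dioxan-3-yl]acetate
Conditions: K2CO3 (0.3 equiv), MeOH, 0 °C
Reagents that add atoms: none
Why: Methoxide‑catalysed protodesilylation frees the terminal alkyne, the methyl ester is unchanged in MeOH, and brief cold exposure avoids base‑induced opening of the β‑peroxy ester.

## Compound list

1 | hex-5-ynoic acid | C#CCCCC(=O)O | starting material
2 | hept-6-yn-2-one | CC(=O)CCCC#C | intermediate
3 | 2-(hept-6-yn-2-ylidene)-1,1-dimethylhydrazine | CN(C)N=C(C)CCCC#C | intermediate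
4 | but-3-en-1-ol | C=CCCO | starting material
5 | (but-3-en-1-yloxy)(tert-butyl)dimethylsilane | C=CCCO[Si](C)(C)C(C)(C)C | intermediate
6 | rac-tert-butyldimethyl[2-(oxiran-2-yl)ethoxy]silane | CC(C)(C)[Si](C)(C)OCCC1CO1 | intermediate
7 | (S)-tert-butyldimethyl[2-(oxiran-2-yl)ethoxy]silane | CC(C)(C)[Si](C)(C)OCC[C@H]1CO1 | intermediate
8 | (9R)-11-[(tert-butyldimethylsilyl)oxy]-6-(2,2-dimethylhydrazinylidene)undec-1-yn-9-ol (not isolated) | CC(C)(C)[Si](C)(C)OCC[C@H](O)CCC(=NN(C)C)CCCC#C | intermediate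
9 | (9R)-11-[(tert-butyldimethylsilyl)oxy]-9-hydroxyundec-1-yn-6-one | CC(C)(C)[Si](C)(C)OCC[C@H](O)CCC(=O)CCCC#C | intermediate
10 | (3R)-1-[(tert-butyldimethylsilyl)oxy]-6-methylideneundec-10-yn-3-ol | CC(C)(C)[Si](C)(C)OCC[C@H](O)CCC(=C)CCCC#C | intermediate
11 | (3R)-1-[(tert-butyldimethylsilyl)oxy]-6-methylideneundec-10-yn-3-yl methanesulfonate | CC(C)(C)[Si](C)(C)OCC[C@H](OS(C)(=O)=O)CCC(=C)CCCC#C | intermediate
12 | (3R)-1-[(tert-butyldimethylsilyl)oxy]-6-hydroperoxy-6-methoxyundec-10-yn-3-yl methanesulfonate (C6 epimers) | CC(C)(C)[Si](C)(C)OCC[C@H](OS(C)(=O)=O)CCC(OC)(OO)CCCC#C | intermediate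
13 | tert-butyl{2-[(3S)-6-methoxy-6-(pent-4-yn-1-yl)-1,2-dioxan-3-yl]ethoxy}dimethylsilane (C6 epimers) | C#CCCCC1(OC)CC[C@@H](CCO[Si](C)(C)C(C)(C)C)OO1 | intermediate
14 | 2-[(3S,6R)-6-methoxy-6-(pent-4-yn-1-yl)-1,2-dioxan-3-yl]ethan-1-ol | C#CCCC[C@]1(OC)CC[C@@H](CCO)OO1 | intermediate
15 | 2-[(3S,6R)-6-methoxy-6-(pent-4-yn-1-yl)-1,2-dioxan-3-yl]acetic acid | C#CCCC[C@]1(OC)CC[C@@H](CC(=O)O)OO1 | intermediate
16 | methyl 2-[(3S,6R)-6-methoxy-6-(pent-4-yn-1-yl)-1,2-dioxan-3-yl]acetate | C#CCCC[C@]1(OC)CC[C@@H](CC(=O)OC)OO1 | intermediate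
17 | prop-2-yn-1-ol | C#CCO | starting material
18 | 1-bromoheptane | CCCCCCCBr | starting material
19 | dec-2-yn-1-ol | CCCCCCCC#CCO | intermediate
20 | dec-9-yn-1-ol | C#CCCCCCCCCO | intermediate
21 | trimethyl{[10-(trimethylsilyl)dec-9-yn-1-yl]oxy}silane (not isolated) | C[Si](C)(C)C#CCCCCCCCCO[Si](C)(C)C | intermediate
22 | 10-(trimethylsilyl)dec-9-yn-1-ol | C[Si](C)(C)C#CCCCCCCCCO | intermediate
23 | 10-(trimethylsilyl)dec-9-ynal | C[Si](C)(C)C#CCCCCCCCC=O | intermediate
24 | [(10E)-11-iodoundec-10-en-1-yn-1-yl]trimethylsilane | C[Si](C)(C)C#CCCCCCCC/C=C/I | intermediate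
25 | methyl 2-[(3S,6R)-6-methoxy-6-[(6E)-16-(trimethylsilyl)hexadec-6-ene-4,15-diyn-1-yl]-1,2-dioxan-3-yl]acetate | C[Si](C)(C)C#CCCCCCCC/C=C/C#CCCC[C@]1(OC)CC[C@@H](CC(=O)OC)OO1 | intermediate
26 | methyl 2-[(3S,6R)-6-methoxy-6-[(6E)-hexadec-6-ene-4,15-diyn-1-yl]-1,2-dioxan-3-yl]acetate | C#CCCCCCCC/C=C/C#CCCC[C@]1(OC)CC[C@@H](CC(=O)OC)OO1 | target

## Step count and risks

Total step count: 20.
Longest linear sequence: 13 (steps 3–13, 19, 20, from but-3-en-1-ol).

**Step 10** (peroxide ring closure) is the most likely to fail, because E2 elimination of the secondary mesylate and base‑induced O–O fragmentation compete with the 6‑exo SN2. The fallback sets out from mesylate 11 and brings the O–O unit in intermolecularly, closing the ring at the ketal carbon instead. 2‑Methoxyprop‑2‑yl hydroperoxide (CC(C)(OC)OO) with CsOH·H2O in DMF displaces the mesylate with inversion to give the mixed peroxyketal tert-butyl({(3S)-3-[(2-methoxypropan-2-yl)peroxy]-6-methylideneundec-10-yn-1-yl}oxy)dimethylsilane F5. Ozonolysis in CH2Cl2 at −78 °C with Me2S work‑up gives the ketone (9S)-11-[(tert-butyldimethylsilyl)oxy]-9-[(2-methoxypropan-2-yl)peroxy]undec-1-yn-6-one F6. TsOH in MeOH then removes the methoxypropyl and TBS groups, and the freed secondary hydroperoxide closes onto the ketone as the methyl peroxyketal under the same thermodynamic control. The fallback comes back to the route at 14.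

**Step 6** (dilithio hydrazone/epoxide opening) can fail through poor solubility or reactivity of the acetylide/aza‑enolate dianion, or through competing acetylide attack. The fallback sets out from epoxide 7 and propargyl alcohol 17 and builds the same bond with a 2‑substituted allyl Grignard reagent. Bought 5‑chloropent‑1‑yne (C#CCCCCl) is C‑silylated (n‑BuLi, TMSCl) to (5-chloropent-1-yn-1-yl)trimethylsilane F1. Its Grignard reagent adds across 17 under CuI catalysis (anti‑carbomagnesiation) to give 2-methylidene-7-(trimethylsilyl)hept-6-yn-1-ol F2. MsCl/LiCl/collidine gives the allylic chloride [6-(chloromethyl)hept-6-en-1-yn-1-yl]trimethylsilane F3. The derived allylmagnesium chloride opens 7 at CH2 to give (3R)-1-[(tert-butyldimethylsilyl)oxy]-6-methylidene-11-(trimethylsilyl)undec-10-yn-3-ol F4. K2CO3/MeOH removes the alkynyl silyl group and the fallback comes back to the route at 10, making steps 1, 2 and 7 unnecessary.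

**Step 20** (final desilylation) risks base‑induced retro‑oxa‑Michael opening and reclosure of the β‑peroxy ester, which would epimerise the ring CH. The fallback sets out from alcohol 14 and iodide 24 and removes the silyl group before any ester exists. Sonogashira coupling under the step 19 conditions gives 2-[(3S,6R)-6-methoxy-6-[(6E)-16-(trimethylsilyl)hexadec-6-ene-4,15-diyn-1-yl]-1,2-dioxan-3-yl]ethan-1-ol F7. K2CO3/MeOH gives the terminal alkyne 2-[(3S,6R)-6-methoxy-6-[(6E)-hexadec-6-ene-4,15-diyn-1-yl]-1,2-dioxan-3-yl]ethan-1-ol F8, which has no acidic α‑CH2 yet. TEMPO/PhI(OAc)2 in aqueous MeCN gives 2-[(3S,6R)-6-methoxy-6-[(6E)-hexadec-6-ene-4,15-diyn-1-yl]-1,2-dioxan-3-yl]acetic acid F9. TMSCHN2 then comes back to the route at 26.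

## Further compounds

F1 | step 6 | (5-chloropent-1-yn-1-yl)trimethylsilane | C[Si](C)(C)C#CCCCCl
F2 | step 6 | 2-methylidene-7-(trimethylsilyl)hept-6-yn-1-ol | C=C(CO)CCCC#C[Si](C)(C)C
F3 | step 6 | [6-(chloromethyl)hept-6-en-1-yn-1-yl]trimethylsilane | C=C(CCl)CCCC#C[Si](C)(C)C
F4 | step 6 | (3R)-1-[(tert-butyldimethylsilyl)oxy]-6-methylidene-11-(trimethylsilyl)undec-10-yn-3-ol | CC(C)(C)[Si](C)(C)OCC[C@H](O)CCC(=C)CCCC#C[Si](C)(C)C
F5 | step 10 | tert-butyl({(3S)-3-[(2-methoxypropan-2-yl)peroxy]-6-methylideneundec-10-yn-1-yl}oxy)dimethylsilane | CC(C)(C)[Si](C)(C)OCC[C@@H](OOC(C)(C)OC)CCC(=C)CCCC#C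
F6 | step 10 | (9S)-11-[(tert-butyldimethylsilyl)oxy]-9-[(2-methoxypropan-2-yl)peroxy]undec-1-yn-6-one | CC(C)(C)[Si](C)(C)OCC[C@@H](OOC(C)(C)OC)CCC(=O)CCCC#C
F7 | step 20 | 2-[(3S,6R)-6-methoxy-6-[(6E)-16-(trimethylsilyl)hexadec-6-ene-4,15-diyn-1-yl]-1,2-dioxan-3-yl]ethan-1-ol | C[Si](C)(C)C#CCCCCCCC/C=C/C#CCCC[C@]1(OC)CC[C@@H](CCO)OO1
F8 | step 20 | 2-[(3S,6R)-6-methoxy-6-[(6E)-hexadec-6-ene-4,15-diyn-1-yl]-1,2-dioxan-3-yl]ethan-1-ol | C#CCCCCCCC/C=C/C#CCCC[C@]1(OC)CC[C@@H](CCO)OO1
F9 | step 20 | 2-[(3S,6R)-6-methoxy-6-[(6E)-hexadec-6-ene-4,15-diyn-1-yl]-1,2-dioxan-3-yl]acetic acid | C#CCCCCCCC/C=C/C#CCCC[C@]1(OC)CC[C@@H](CC(=O)O)OO1
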